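The earlier runs and the new flask are calculated for an exercise; noise was put on by code.

At 40 h, the time I was to read the flask, its second portion of reagent had stood in it for 20 h, and the winter and autumn runs had been dosed on the same timetable.

all flasks: substrate 0.25 M; reagent 0.375 M (in portions, 2)

|  | capture agent | remark | time |
|---|---|---|---|
| winter | 0.017 M | run made earlier; portions every 20 h |  |
| autumn | 0.038 M | run made earlier; portions every 20 h |  |
| flask | 0.0250 M | the portions of reagent follow each other after 20 h, the first at the start | 40 h |

So the recipes part at [capture agent], which in the scheme on offer takes single product and not substrate.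

| run | time / h | substrate / % | single product / % |
|---|---|---|---|
| winter | 8.00 | 84.2 | 13.2 |
| winter | 15.0 | 76.9 | 21.9 |
| winter | 25.0 | 60.0 | 31.3 |
| winter | 30.0 | 51.8 | 34.4 |
| winter | 40.0 | 40.6 | 36.4 |
| winter | 50.0 | 33.7 | 36.9 |
| autumn | 3.00 | 93.1 | 6.6 |
| autumn | 10.0 | 81.0 | 16.3 |
| autumn | 15.0 | 76.0 | 20.0 |
| autumn | 25.0 | 59.9 | 29.0 |
| autumn | 40.0 | 38.9 | 36.0 |
| autumn | 50.0 | 33.7 | 33.6 |

(standard deviation of a reading: 1 percentage point)

The substrate columns agree with that: at 50.0 h both runs read 33.7 %, and at 40.0 h they read 40.6 % and 38.9 %, a gap of 1.7 percentage points on a scatter of 1 point. So I counted lifetimes, and the two runs gave on average 0.923 at that time for the lifetime count, the natural logarithm of substrate charged over substrate standing. On the scheme on offer this count is a pseudo-first-order decay summed over a changing [reagent], and I carried it unchanged to the flask, since its reagent timetable was the same. It bore on substrate, and for the other two answers I had no reckoning of my own.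

1. the substrate standing at 40 h, as a percentage of the substrate charged
2. the single product standing at 40 h, as a percentage of the substrate charged
3. the bis adduct standing at 40 h, as a percentage of the substrate charged

The forecast gave 39.8 % substrate, 36 % single product and 21 % bis adduct, and its ground for the first was this: “The capture agent acts only on the single product, so substrate decay should barely depend on it.”

The flask gave 39.9 % substrate, 35.9 % single product and 18.8 % bis adduct, and the forecast held.

    substrate + reagent → single product (k = 3.47 × 10⁻⁵ M⁻¹ s⁻¹)
    reagent + single product → bis adduct (k = 2.86 × 10⁻⁵ M⁻¹ s⁻¹)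
    single product + capture agent → trapped intermediate (k = 9.31 × 10⁻⁵ M⁻¹ s⁻¹)

The flask's own lifetime count was 0.919, against 0.923 from the earlier runs, and with the capture step struck out substrate stood at 40.1 %. I then scaled the count to the neighbouring flask charged with 0.094 M of reagent, a quarter of the charge, where 42.4 % of its own reagent charge remained after 40.0 h, against 47 % in the flask. That gave a count of 0.231, hence 79.4 % substrate, and that neighbour stood at 80.0 %.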